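## Structural features

The target 11 consists of two identical benzene rings, ring A and ring B, joined only through one sp3 carbon (the bridging CH2) between C5 and C5′. It has a mirror plane through that carbon and no stereocentre. Each ring is hexasubstituted: butanoyl at C1, hydroxyl at C2, C4 and C6, methyl at C3 and the bridge at C5. The fragile elements are the electron-rich rings (air-sensitive, above all in base), the diarylmethane link (open to retro-Friedel–Crafts or retro-Michael scission and scrambling) and the aryl ketones (open to retro-Claisen deacylation). With no stereochemistry, the real difficulty is positional: twelve ring carbons must each receive a defined substituent, and substitution on a phloroglucinol offers only statistical or directing-group control with O- versus C-selectivity problems. The alternation of oxygenated carbons (C2, C4, C6 and the ketone carbon) with carbon-substituted ones (C1, C3, C5) marks each ring as a folded tetraketide, C6(=O)–C5–C4(=O)–C3–C2(=O)–C1–C(=O)Pr. The key step exploits this: the C1–C6 bond of ring A and the C1′–C6′ bond of ring B are formed at the same time by Claisen cyclisation of a CH2-bridged bis(tetraketide) stored as the bis(pyranone) 9. Both rings therefore appear fully substituted in the last step, and the bridge between C5 and C5′ is made before any arene exists.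

## Logic of the disconnections

**11 ⇒ 9 (through 10).** The bonds cut are C1–C6 in ring A and C1′–C6′ in ring B, each between the acyl-bearing carbon and the hydroxylated carbon next to the bridge. This retro-Claisen opening turns each arene into a 3,5,7-trioxo ester arm (10). Tying each ester carbonyl back to its 5-enol oxygen gives the two lactone rings of 9, a stable isomer of 11. Two hexasubstituted benzene rings are thus traded for two 2-pyranones. The forward step must open both lactones and close both carbocycles in the Claisen mode, not the aldol mode, without breaking the C–CH2–C bridge.

**9 ⇒ 6 + 7.** The bonds cut are the two C3–CH2 bonds of 9 (C5–CH2 and C5′–CH2 of 11). C3 of 6 is the enolic carbon of a cyclic 1,3-dicarbonyl system and is the natural nucleophile towards 7, and the symmetry halves the problem. The forward step must react at ring C3 and not at the side-chain methylene, and must stop at the 2:1 adduct.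

**6 ⇒ 4 + 5.** The bond cut joins the side-chain CH2 to the ketone carbon, which is the future C1–C(=O) aryl–acyl bond of 11. It is made as a Claisen acylation at the pyranone stage, so no Friedel–Crafts reaction is needed. The forward step must metalate the 6-methyl group of 4 and not the 5-methyl group, and must stop after one acylation by 5.

**4 ⇒ 3.** The lactone C–O bond is cut, giving an acyclic 3,5-dioxo acid. The forward lactonisation must outrun decarboxylation of the β-keto acid.

**3 ⇒ 1 + 2.** The bond cut joins the carboxyl carbon to its CH2. Since 1 is symmetric, its two methyl groups are equivalent and no regiochemical choice arises. The forward step must carboxylate the terminal carbanion of the dianion, not the internal one.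

## Other disconnections considered

Alternative 1: Cut both aryl–CH2 bonds of 11. Forward, 2-methylbenzene-1,3,5-triol A1 is C-butanoylated to 1-(2,4,6-trihydroxy-3-methylphenyl)butan-1-one A2, and two molecules of A2 are condensed with 7. This is the first route that comes to mind and the shortest on paper, so it is not set aside for length. It leaves all positional control to electrophilic substitution: A1 has two equivalent free positions, so mono- versus bis-acylation and O- versus C-acylation must be controlled. It also handles air-sensitive polyphenols in every step and builds neither ring. The chosen plan fixes every substituent by chain connectivity and meets an arene only in the last flask.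

Alternative 2: Cut both aryl–C(=O) bonds of 11 in a two-directional sense. Forward, 2,2′-methylenebis(4-methylbenzene-1,3,5-triol) A3 (from A1 and 7) undergoes double Lewis-acid-mediated C-butanoylation at its only two free positions. The acid needed for C-acylation can protonate the bridge-bearing ring carbons of this very electron-rich diarylmethane, so retro-Friedel–Crafts scission and scrambling of the bridge are expected to compete. Six free hydroxyl groups also invite O-acylation. The chosen plan never exposes the bridge to a Lewis acid.

Alternative 3: Cut only one aryl–CH2 bond of 11, copying the presumed biosynthetic origin of the bridge from a C-methyl group. Forward, 1-(2,4,6-trihydroxy-3,5-dimethylphenyl)butan-1-one A4 is dehydrogenated by a quinone-type hydride acceptor to the o-quinone methide 2-butanoyl-3,5-dihydroxy-4-methyl-6-methylidenecyclohexa-2,4-dien-1-one A5, which is captured at the free position of A2. The plan needs two different monomers. The oxidant cannot be expected to tell the C-methyl groups of A4, A2 and the product apart, so isomeric and over-oxidised diarylmethanes are likely. The chosen plan uses one monomer and has no oxidation step.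

Key step: step 5

Assumption: 1, 2, 5 and 7 (as 37% aqueous solution) are taken as commercial. Intermediates 8 and 10 are drawn as neutral compounds although they exist in the flask as enol or magnesium enolate forms.

## Steps

Step 1
Reactants: 1 3-methylpentane-2,4-dione; 2 carbon dioxide
Product: 3 4-methyl-3,5-dioxohexanoic acid
Conditions: LiN(iPr)2 (2.2 equiv), THF, −78 → 0 °C; CO2 (g), −78 °C; cold 1 M HCl
Reagents that add atoms: none
Why: Dianion chemistry of a β-diketone: the second deprotonation takes place at a terminal methyl group, and this terminal carbanion, the more basic and more nucleophilic site, is carboxylated; the two methyl groups of 1 are equivalent, so only one acid can form.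

Step 2
Reactants: 3 4-methyl-3,5-dioxohexanoic acid
Product: 4 4-hydroxy-5,6-dimethyl-2H-pyran-2-one
Conditions: Ac2O (3 equiv), CH2Cl2, 0 °C → rt
Reagents that add atoms: none
Why: Cyclodehydration of a 3,5-dioxo acid to a 4-hydroxy-2-pyranone: the mixed anhydride is attacked by the enol oxygen of the C5 ketone (6-exo-trig lactonisation) and the product settles as the conjugated vinylogous acid.

Step 3
Reactants: 4 4-hydroxy-5,6-dimethyl-2H-pyran-2-one; 5 methyl butanoate
Product: 6 4-hydroxy-5-methyl-6-(2-oxopentyl)-2H-pyran-2-one
Conditions: LiN(iPr)2 (3.3 equiv), THF, −78 °C; 5 (1.1 equiv), −78 → 0 °C; 1 M HCl
Reagents that add atoms: none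
Why: Claisen acylation of a pyranone dianion: after the 4-OH proton, the base removes a proton of the 6-methyl group, which is vinylogously conjugated with the C4 carbonyl, whereas the 5-methyl group is cross-conjugated and not acidified; the third equivalent of base keeps the more acidic product as its enolate and so prevents a second addition.

Step 4
Reactants: 6 4-hydroxy-5-methyl-6-(2-oxopentyl)-2H-pyran-2-one (2 equiv); 7 formaldehyde
Product: 9 3,3′-methylenebis[4-hydroxy-5-methyl-6-(2-oxopentyl)-2H-pyran-2-one], via 5-methyl-3-methylidene-6-(2-oxopentyl)-2H-pyran-2,4(3H)-dione 8 (not isolated)
Conditions: 37% aq. CH2O (0.5 equiv), EtOH–H2O, rt → 50 °C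
Reagents that add atoms: none
Why: Knoevenagel condensation at the enolic C3 gives the methylidene dione 8, a strong Michael acceptor that is captured at C3 by a second molecule of 6, as in the formation of methylene-bridged dimers from 4-hydroxycoumarin; the side-chain methylene sits in the keto form and should be far less nucleophilic than the ring enol.

Step 5
Reactants: 9 3,3′-methylenebis[4-hydroxy-5-methyl-6-(2-oxopentyl)-2H-pyran-2-one]
Product: 11 methylene-bis-methylphlorobutyrophenone, via dimethyl 2,4-bis(2-methyl-3,5-dioxooctanoyl)pentanedioate 10 (not isolated)
Conditions: Mg(OMe)2 (10 equiv), degassed MeOH, reflux, Ar; cold 1 M HCl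
Reagents that add atoms: none
Why: Mg(OMe)2 deprotonates both 4-hydroxyl groups, and methoxide adds to each lactone carbonyl (pyranone C2) and opens the ring to the bis(methyl 3,5,7-trioxoalkanoate) 10, held as its magnesium enolate chelates. In each arm the methylene between the 5- and 7-ketones, the most acidic CH2 of the chain, attacks the ester carbonyl in a Claisen (Dieckmann-type) closure; loss of methoxide and enolisation of the resulting cyclohexane-1,3,5-trione give the arene, so the overall change 9 → 11 is an isomerisation. The closest known reaction type is the Mg(OMe)2-induced Claisen cyclisation of 6-(2-oxoalkyl)-4-hydroxy-2-pyranones and of 3,5,7-trioxoalkanoates to acylphloroglucinols, the laboratory counterpart of the polyketide Claisen cyclisation. Both rings close in the carbocyclic 6-exo-trig mode, forming C1–C6 and C1′–C6′. No stereocentre is formed, and the enolisable stereocentres of 10 vanish on aromatisation. The step needs Claisen and not aldol selectivity: in 10 the ester α-carbon carries the bridging CH2, so the aldol adduct onto the 7-ketone (the resorcylate pathway) has a quaternary carbon, cannot aromatise and stays reversible, while the magnesium chelate lowers the electrophilicity of the ketones. Closures between the two arms likewise end in adducts that cannot aromatise, so both arms should funnel into the aromatic sink. The position of every substituent is fixed by the chain: pyranone C3 (bridge) becomes C5, pyranone C5 (methyl) becomes C3, and the side-chain CH2 with its ketone becomes C1 with the butanoyl group.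

## Compound list

1 | 3-methylpentane-2,4-dione | CC(=O)C(C)C(C)=O | starting material
2 | carbon dioxide | O=C=O | starting material
3 | 4-methyl-3,5-dioxohexanoic acid | CC(=O)C(C)C(=O)CC(=O)O | intermediate
4 | 4-hydroxy-5,6-dimethyl-2H-pyran-2-one | CC1=C(C)C(O)=CC(=O)O1 | intermediate
5 | methyl butanoate | CCCC(=O)OC | starting material
6 | 4-hydroxy-5-methyl-6-(2-oxopentyl)-2H-pyran-2-one | CCCC(=O)CC1=C(C)C(O)=CC(=O)O1 | intermediate
7 | formaldehyde | C=O | starting material
8 | 5-methyl-3-methylidene-6-(2-oxopentyl)-2H-pyran-2,4(3H)-dione | CCCC(=O)CC1=C(C)C(=O)C(=C)C(=O)O1 | intermediate
9 | 3,3′-methylenebis[4-hydroxy-5-methyl-6-(2-oxopentyl)-2H-pyran-2-one] | CCCC(=O)CC1=C(C)C(O)=C(CC2=C(O)C(C)=C(CC(=O)CCC)OC2=O)C(=O)O1 | intermediate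
10 | dimethyl 2,4-bis(2-methyl-3,5-dioxooctanoyl)pentanedioate (mixture of stereoisomers, all centres enolisable) | CCCC(=O)CC(=O)C(C)C(=O)C(CC(C(=O)OC)C(=O)C(C)C(=O)CC(=O)CCC)C(=O)OC | intermediate
11 | methylene-bis-methylphlorobutyrophenone, 1,1′-[methylenebis(2,4,6-trihydroxy-5-methyl-3,1-phenylene)]di(butan-1-one) | CCCC(=O)c1c(O)c(C)c(O)c(Cc2c(O)c(C)c(O)c(C(=O)CCC)c2O)c1O | target

## Step count and least certain steps

Total step count: 5. Longest linear sequence: 5 (steps 1 to 5).

**Step 5 (key step).** The most likely failure is scission of the methylene bridge by retro-Michael fragmentation of the ring-opened arms in hot alkoxide, with scrambling of the halves. Arrest after closure of one ring, and retro-Claisen loss of a butanoyl group by methanolysis, are also possible. These arise because the bridge carbon of 10 sits between two β-keto ester carbons and the triketone is open to alkoxide attack. Fallback: set out from 6 and carry out the Mg(OMe)2 cyclisation on the monomer, which should give 1-(2,4,6-trihydroxy-3-methylphenyl)butan-1-one F1. Two molecules of it are then condensed at their only free ring position with 7 in dilute aqueous base at room temperature, which returns to the route at 11. The ring is then still built from the chain, but the bridge is made after aromatisation.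

**Step 4.** The most likely failure is loss of site selectivity between ring C3 and the side-chain methylene of 6, or further condensation beyond the 2:1 adduct, because the side chain is also a 1,3-dicarbonyl-like position. Fallback: set out from 4, which has no side-chain methylene, and condense it with 7 to give 3,3′-methylenebis(4-hydroxy-5,6-dimethyl-2H-pyran-2-one) F2. Its tetraanion (LiN(iPr)2 in excess, THF, −78 °C) is then acylated at both 6-methyl groups with 5 in a two-directional chain extension, which returns to the route at 9.

**Step 3.** The most likely failure is incomplete or misdirected metalation, with proton transfer from the ester to the dianion and poor solubility of the dianion, leading to low conversion. Fallback: set out from 1 and acylate its dianion with 5 to give 3-methylnonane-2,4,6-trione F3. Its trianion is carboxylated with 2 at the terminal methyl group to give 4-methyl-3,5,7-trioxodecanoic acid F4, and cyclodehydration with Ac2O returns to the route at 6. The side chain is then in place before the pyranone is formed.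

**Step 2.** The most likely failure is decarboxylation of the β-keto acid before lactonisation, or O-acetylation of the 4-hydroxyl group of the product. Fallback: set out from 3 and esterify it with TMSCHN2 in MeOH–toluene at 0 °C to give methyl 4-methyl-3,5-dioxohexanoate F5. Base-induced lactonisation (DBU, toluene, reflux) then returns to the route at 4. This closes the ring by transesterification of a stable ester in place of activation of the labile acid.

## Further compounds

F1 | step 5 | 1-(2,4,6-trihydroxy-3-methylphenyl)butan-1-one | CCCC(=O)c1c(O)c(C)c(O)cc1O
F2 | step 4 | 3,3′-methylenebis(4-hydroxy-5,6-dimethyl-2H-pyran-2-one) | CC1=C(C)C(O)=C(CC2=C(O)C(C)=C(C)OC2=O)C(=O)O1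
F3 | step 3 | 3-methylnonane-2,4,6-trione | CCCC(=O)CC(=O)C(C)C(C)=O
F4 | step 3 | 4-methyl-3,5,7-trioxodecanoic acid | CCCC(=O)CC(=O)C(C)C(=O)CC(=O)O
F5 | step 2 | methyl 4-methyl-3,5-dioxohexanoate | CC(=O)C(C)C(=O)CC(=O)OC
A1 | alternative 1 | 2-methylbenzene-1,3,5-triol | Cc1c(O)cc(O)cc1O
A2 | alternative 1 | 1-(2,4,6-trihydroxy-3-methylphenyl)butan-1-one | CCCC(=O)c1c(O)c(C)c(O)cc1O
A3 | alternative 2 | 2,2′-methylenebis(4-methylbenzene-1,3,5-triol) | Cc1c(O)cc(O)c(Cc2c(O)cc(O)c(C)c2O)c1O
A4 | alternative 3 | 1-(2,4,6-trihydroxy-3,5-dimethylphenyl)butan-1-one | CCCC(=O)c1c(O)c(C)c(O)c(C)c1O
A5 | alternative 3 | 2-butanoyl-3,5-dihydroxy-4-methyl-6-methylidenecyclohexa-2,4-dien-1-one | CCCC(=O)C1=C(O)C(C)=C(O)C(=C)C1=O
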